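The pitfall in this flask is to take charged enzyme as a plain multiplier of the rate: added ligand parks enzyme as idle complex, and here 6.0 µM of added ligand stands against 5.70 µM of enzyme.

common to all: enzyme 0.057 mol%
- south-west: substrate 10 mM; added ligand 3 µM; run made earlier
- north-east: substrate 10 mM; added ligand 12 µM; run made earlier
- north: substrate 15 mM; added ligand 6 µM; run made earlier
- flask: substrate 10 mM; added ligand 6.0 µM

| run | time / min | product / % | substrate / % |
|---|---|---|---|
| south-west | 1.50 | 13.5 | 85.4 |
| south-west | 3.00 | 26.2 | 75.2 |
| south-west | 5.00 | 40.0 | 59.8 |
| south-west | 6.00 | 46.8 | 54.4 |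
| south-west | 8.00 | 57.1 | 43.7 |
| south-west | 10.0 | 65.5 | 32.1 |
| north-east | 0.833 | 0 | 98.4 |
| north-east | 1.33 | 2.5 | 98.5 |
| north-east | 2.00 | 2.2 | 100.9 |
| north-east | 4.00 | 5.5 | 93.3 |
| north-east | 6.00 | 6.7 | 91.2 |
| north-east | 10.0 | 14.0 | 88.0 |
| north | 0.833 | 7.1 | 93.4 |
| north | 1.33 | 10.7 | 90.0 |
| north | 2.50 | 19.5 | 82.6 |
| north | 5.00 | 35.0 | 66.0 |
| north | 10.0 | 57.4 | 42.9 |

(scatter of a reading: 1 percentage point)

- apparent order in enzyme when 10% of the substrate are converted (percent change of the rate of making product for one percent more enzyme charged)
- factor on the rate of making product when 10% of the substrate are converted if enzyme is charged twice over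

- the numbers in the tables scatter with a standard deviation of 1 percentage point
- steps under discussion: substrate + enzyme -> product + enzyme; 2 enzyme <-> resting dimer; enzyme + added ligand <-> idle complex

I read the runs as pseudo-first-order in substrate, so the last product readings give rate constants of 0.106 /min in south-west and 0.0151 /min in north-east. South-west charges less ligand than enzyme, so I take its free enzyme as the difference, 2.70 µM. At equal substrate I let the rate constant scale with free enzyme, so north-east has 0.383 µM free, and its balance gives a reading of the dissociation constant, 0.481 µM.

The balance of this flask then gives free enzyme x = 1.31 µM, idle complex c = 4.39 µM and free ligand l = 1.61 µM. Now I follow one extra enzyme molecule. Differentiating the balance, its chance of ending free is x/(x + c·l/charged ligand) = 0.527, while the share free now is 23.0%. That chance over that share is the leverage, which is the apparent order: 2.29. Doubling the enzyme in the same balance gives 5.86 µM free, a factor of 4.47 with no resting dimer counted.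

The forecast says order 2.2 and factor 3.3, a factor lower than mine, and starts from “The flask sits almost at equivalence”.

The flask gives order 2.2 and factor 3.65.

    substrate + enzyme → product + enzyme, rate k1*[substrate]*[enzyme]/(1 + ([substrate]/Km1) + ([product]/Kp1)) (6.60 mM, 9.00 mM, k = 1600 /M/s)
    2 enzyme ⇌ resting dimer (K = 43000 /M, k = 13000 /M/s)
    enzyme + added ligand ⇌ idle complex, settled at all times (K = 2.30 × 10⁶ /M)

After 12.0 min the flask holds 20.8% of its enzyme free, 77.0% as idle complex and 26.8% of its ligand free, and these shares put the leverage at 2.41, against my 2.29. Part of the steepness comes from the parking as idle complex. In the simulated run of this flask without that parking, where the resting dimer stays, the apparent order is 0.79.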